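Assumption: the acyl chain is read as forty carbons including the carbonyl carbon (tetracontanoyl). Every intermediate with thirty or more chain carbons is treated as a wax that must be handled in warm THF, toluene or benzene-containing mixtures.

**Compound numbering used throughout**

1 1-triacontanol; 2 1-bromotriacontane; 3 10-bromodecanoic acid; 4 triacontylmagnesium bromide (not isolated); 5 chloromagnesium 10-bromodecanoate (not isolated); 6 tetracontanoic acid; 7 2-bromoethanol; 8 2-bromoethyl tetracontanoate; 9 4-bromophenol; 10 (4-bromophenoxy)(tert-butyl)dimethylsilane; 11 4-[(tert-butyldimethylsilyl)oxy]phenethyl tetracontanoate; 12 4-hydroxyphenethyl tetracontanoate (target).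

## Analysis of the target

The target 12 is the ester of an unbranched, saturated C40 acid (C1 carbonyl, C2–C39 methylene, C40 methyl) with the primary hydroxyl of a 2-arylethanol. Its only ring is a para-disubstituted benzene that carries the O–CH2–CH2 tether at C1' and a free phenolic OH at C4'. There is no stereocentre and no double-bond geometry, so all selectivity questions are questions of chemoselectivity. The sensitive groups are the ester, which after its formation tolerates neither strong base, hydride nor unbuffered nucleophiles, and the phenol, which is acidic, oxidisable and a competing acyl acceptor. The main difficulty is physical and analytical: the long-chain intermediates dissolve only in warm solvents, and homologues that differ by one or two methylene groups cannot be separated, so the chain length must be fixed by the carbon count of the building blocks. The strategy rests on the bond between aromatic C1' (para to the phenolic oxygen) and the benzylic CH2 of the tether. Because the next carbon carries the acyloxy group, this bond can be made from an aryl bromide and a 2-bromoethyl ester, provided the two-carbon unit reacts as a radical and never as a carbanion.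

## Retrosynthetic reasoning

**12 from 11 (O–Si bond).** The phenol is carried through the coupling as a tert-butyldimethylsilyl ether. A free phenol would be deprotonated by the carbonate base of the coupling and could bind nickel or quench radicals. The aryl O–Si bond is chosen because it is cleaved by buffered fluoride under conditions that leave an alkyl ester alone. The forward step only has to remove silicon.

**11 from 8 and 10 (C1'–CH2 bond).** The obvious cut at the ester C–O bond would demand a building block that already holds the aryl–CH2 bond, and a discrimination between its two hydroxyl groups. Cutting the aryl–CH2 bond instead divides the molecule into an aryl bromide 10 and an alkyl bromide 8, each reachable by simple, dependable steps. It also places the single uncertain step late and convergent. An organometallic version of this cut is not possible, since a metal on the carbon next to an acyloxy group eliminates the carboxylate. The forward reaction therefore has to activate the two bromides by different mechanisms, oxidative addition for 10 and halogen-atom abstraction for 8, and join an sp2 to an sp3 carbon without touching the ester or the silyl ether.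

**8 from 6 and 7 (ester C–O bond).** The bromide is bought in place in 7, so no functional-group change is needed after esterification. The forward step is a plain esterification of a long-chain acid with a small primary alcohol used in excess.

**6 from 4 and 5 (C10–C11 bond of the chain).** The cut leaves a C10 ω-bromo acid 3, carried as its magnesium carboxylate 5, and a C30 Grignard reagent 4. Copper-catalysed sp3–sp3 coupling gives the saturated chain directly. No oxidation level has to be adjusted afterwards, no double bond can migrate, and the carboxyl group needs no protecting group. The chain length is fixed as 30 + 10.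

**2 from 1 (C–Br from C–OH).** The bromide 2, from which 4 is made, comes from the commercial C30 alcohol 1 by substitution at a primary carbon.

**10 from 9 (O–Si bond).** Silylation of the commercial bromophenol 9 gives the aryl partner in one step.

## Alternatives that were turned down

**Alternative 1:** The chain is cut between C12 and C13, and C1–C12 are drawn from a twelve-membered ring.
- Forward key step: the enamine 4-(cyclododec-1-en-1-yl)morpholine A1 is C-acylated by octacosanoyl chloride A2, and hydrolysis of the acylated enamine gives 2-octacosanoylcyclododecan-1-one A3. Alkaline retro-Claisen opening of the ring ketone of A3 then leads to 13-oxotetracontanoic acid A4, Wolff–Kishner reduction of A4 gives 6, and 6 is esterified with tyrosol A5.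
- For: the chemistry is robust carbonyl chemistry without any transition metal, and the chain length is fixed as 12 + 28.
- Against: the C–C bond formation delivers the 1,3-diketone A3, so ring cleavage to A4 and a hot, strongly basic deoxygenation are needed before the chain is simply saturated. The enamine A1 has to be prepared first, and the C28 acid chloride A2 is no easier to obtain than 2. The last step must acylate only the aliphatic hydroxyl of A5.
- Comparison: this route needs about four operations to reach 6, where the chosen route needs two. Its endgame, ester formation on the intact aryl-ethanol A5, is safer than a photochemical nickel coupling, and that point goes to alternative 1. The chosen strategy offers a chain assembly free of redox adjustments and an arene that is introduced by C–C bond formation, so the aryl bromide can be varied.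

**Alternative 2:** The chain is cut at C10–C11 as an alkene.
- Forward key step: 4-hydroxyphenethyl undec-10-enoate A6 and 1-hentriacontene A7 undergo cross-metathesis with second-generation Grubbs catalyst, with loss of the two terminal methylene groups. This gives 4-hydroxyphenethyl (E)-tetracont-10-enoate A8, and hydrogenation of A8 gives 12.
- For: the free phenol is tolerated, no protecting group is needed, the alkene geometry of A8 is irrelevant, and the sequence is shorter than the chosen one.
- Against: both partners are unhindered terminal alkenes of the same reactivity class, so the cross product A8 forms statistically beside both homodimers. The alkene A7 is not a catalogue compound and has to be made from a C30 precursor. Ruthenium hydride species can move the double bonds before metathesis, and the resulting C39 and C41 esters would be inseparable from 12 after hydrogenation. The ester A6 also needs a selective acylation of A5.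
- Comparison: alternative 2 is stronger on step count and protecting-group economy. The chosen strategy offers a coupling that is cross-selective by mechanism and a chain length set by substitution at saturated carbon.

**Alternative 3:** The chain is cut at C19–C20.
- Forward key step: docosanoic acid A9 and the half-ester 20-[2-(4-acetoxyphenyl)ethoxy]-20-oxoicosanoic acid A10 are co-electrolysed at a platinum anode. Double decarboxylation and radical–radical coupling give 4-acetoxyphenethyl tetracontanoate A11, and the aryl acetate of A11 is then removed selectively to give 12.
- For: both chain pieces derive from abundant fatty acids, and the bond is formed without metal reagents or halides.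
- Against: radical–radical coupling at the anode is statistical, so the symmetrical dimers of both radicals accompany A11 and a large excess of A9 is needed. The half-ester A10 has to be made by a statistical mono-esterification and a selective acylation of A5. The phenol must be masked against anodic oxidation and then unmasked beside an alkyl ester. Long-chain carboxylates dissolve poorly in a polar electrolyte.
- Comparison: alternative 3 is cheaper in reagents, with no iridium or nickel. The chosen strategy offers cross-selectivity by design and a polar, non-statistical chain construction.

Key step: step 5

## Route

**Step 1**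
Reactants: 1 1-triacontanol
Product: 2 1-bromotriacontane
Conditions: CBr4, PPh3, THF, 40 °C
Reagents that add atoms: carbon tetrabromide, BrC(Br)(Br)Br
Why: Appel reaction; the alkoxyphosphonium ion of the primary alcohol is displaced by bromide in an SN2 step under neutral conditions, and warm THF keeps the C30 alcohol dissolved.

**Step 2**
Reactants: 2 1-bromotriacontane; 3 10-bromodecanoic acid
Product: 6 tetracontanoic acid, via triacontylmagnesium bromide 4 (not isolated), via chloromagnesium 10-bromodecanoate 5 (not isolated)
Conditions: 2, Mg, THF, 50 °C; separately 3 (1.2 equiv), MeMgCl, THF, −20 °C; combine, Li2CuCl4 (3 mol%), THF/NMP, 0 → 25 °C; aq. HCl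
Reagents that add atoms: none
Why: Copper-catalysed cross-coupling of a Grignard reagent with a primary alkyl bromide; the carboxylate 5 is inert to 4 at or below ambient temperature, so the organocopper species formed from 4 displaces only the primary bromide and the saturated C40 chain (30 + 10) is obtained on acidification.

**Step 3**
Reactants: 6 tetracontanoic acid; 7 2-bromoethanol
Product: 8 2-bromoethyl tetracontanoate
Conditions: 7 (5 equiv), TsOH·H2O (10 mol%), toluene, reflux, Dean–Stark
Reagents that add atoms: none
Why: Fischer esterification driven by excess alcohol and azeotropic removal of water; boiling toluene keeps 6 in solution and the primary C–Br bond of 7 is stable to acid in a non-nucleophilic medium.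

**Step 4**
Reactants: 9 4-bromophenol
Product: 10 (4-bromophenoxy)(tert-butyl)dimethylsilane
Conditions: TBSCl, imidazole, DMF, 25 °C
Reagents that add atoms: tert-butyldimethylsilyl chloride, CC(C)(C)[Si](C)(C)Cl
Why: Imidazole-mediated O-silylation of a phenol; it masks the acidic O–H before the nickel step and leaves the C–Br bond untouched.

**Step 5**
Reactants: 8 2-bromoethyl tetracontanoate; 10 (4-bromophenoxy)(tert-butyl)dimethylsilane (1.5 equiv)
Product: 11 4-[(tert-butyldimethylsilyl)oxy]phenethyl tetracontanoate
Conditions: NiCl2(dme) (5 mol%), 4,4'-di-tert-butyl-2,2'-bipyridine (5 mol%), Ir[dF(CF3)ppy]2(dtbbpy)PF6 (1 mol%), (Me3Si)3SiH (1.2 equiv), Na2CO3 (2 equiv), DME/PhH (1:1), 450 nm LEDs, 40 °C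
Reagents that add atoms: none
Why: Proposed new method: the closest known reaction type is the silyl-radical-mediated nickel and photoredox cross-electrophile coupling of aryl bromides with unactivated alkyl bromides, which has not been shown for a bromide that carries an acyloxy group on the neighbouring carbon. Zerovalent nickel bound to the bipyridine inserts into the C–Br bond of 10 to give a divalent arylnickel bromide, while the excited trivalent iridium photocatalyst oxidises bromide to a bromine atom that takes the hydrogen of (Me3Si)3SiH. The silyl radical abstracts bromine from 8 much more readily than from the aryl bromide, so each electrophile enters by its own channel and the cross product is favoured over either homodimer. The 2-(acyloxy)ethyl radical is an ordinary primary radical, because loss of an acyloxy radical is strongly uphill and the 1,2-acyloxy shift only exchanges two equivalent CH2 groups, so it reaches nickel unchanged. Its capture gives a trivalent aryl(alkyl)nickel species that should reductively eliminate the aryl–CH2 bond before beta-oxygen or beta-hydrogen elimination sets in, which is why a radical route is preferred to a 2-(acyloxy)ethyl zinc or magnesium reagent. The divalent iridium left by the photocatalytic cycle reduces monovalent nickel back to the zerovalent state. No ring is closed and no stereocentre is formed; the ester, the aryl silyl ether and the alkyl chain are inert to silyl radicals, carbonate and visible light, and benzene as co-solvent with gentle warming keeps the wax in solution.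

**Step 6**
Reactants: 11 4-[(tert-butyldimethylsilyl)oxy]phenethyl tetracontanoate
Product: 12 4-hydroxyphenethyl tetracontanoate
Conditions: TBAF, AcOH (1:1), THF, 25–40 °C
Reagents that add atoms: none
Why: Fluoride-induced desilylation; fluoride attacks silicon and expels the phenoxide, a far better leaving group than an alkoxide, while acetic acid protonates the phenoxide as it forms and keeps the medium non-basic, so the alkyl ester is neither hydrolysed nor transacylated.

## Compound list

1 | 1-triacontanol | CCCCCCCCCCCCCCCCCCCCCCCCCCCCCCO | starting material
2 | 1-bromotriacontane | CCCCCCCCCCCCCCCCCCCCCCCCCCCCCCBr | intermediate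
3 | 10-bromodecanoic acid | OC(=O)CCCCCCCCCBr | starting material
4 | triacontylmagnesium bromide (not isolated) | CCCCCCCCCCCCCCCCCCCCCCCCCCCCCC[Mg]Br | intermediate
5 | chloromagnesium 10-bromodecanoate (not isolated) | BrCCCCCCCCCC(=O)O[Mg]Cl | intermediate
6 | tetracontanoic acid | CCCCCCCCCCCCCCCCCCCCCCCCCCCCCCCCCCCCCCCC(=O)O | intermediate
7 | 2-bromoethanol | OCCBr | starting material
8 | 2-bromoethyl tetracontanoate | CCCCCCCCCCCCCCCCCCCCCCCCCCCCCCCCCCCCCCCC(=O)OCCBr | intermediate
9 | 4-bromophenol | Oc1ccc(Br)cc1 | starting material
10 | (4-bromophenoxy)(tert-butyl)dimethylsilane | CC(C)(C)[Si](C)(C)Oc1ccc(Br)cc1 | intermediate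
11 | 4-[(tert-butyldimethylsilyl)oxy]phenethyl tetracontanoate | CCCCCCCCCCCCCCCCCCCCCCCCCCCCCCCCCCCCCCCC(=O)OCCc1ccc(O[Si](C)(C)C(C)(C)C)cc1 | intermediate
12 | 4-hydroxyphenethyl tetracontanoate | CCCCCCCCCCCCCCCCCCCCCCCCCCCCCCCCCCCCCCCC(=O)OCCc1ccc(O)cc1 | target

## Step count and risk

Total step count: 6. Longest linear sequence: 5 steps (steps 1, 2, 3, 5, 6); step 4 is a one-step side branch.

**Step 5 (key step, proposed new method).**
- What may go wrong: hydrogen-atom transfer from the silane to the 2-(acyloxy)ethyl radical before nickel captures it; beta-acyloxy elimination from an alkylnickel intermediate with loss of the carboxylate; slow oxidative addition to the electron-rich aryl bromide, followed by its hydrodehalogenation; partial precipitation of the wax out of the irradiated solution. Non-phenolic long-chain by-products would be carried on and removed after step 6, where only 12 has a free phenol.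
- Fallback, known chemistry throughout, from 10 back to 11: the same aryl–CH2 bond is made with reversed polarity. Compound 10 is converted with Mg in THF into [4-(tert-butyldimethylsilyloxy)phenyl]magnesium bromide F1. F1 opens ethylene oxide under CuI catalysis (THF, −30 → 0 °C) to give 2-[4-(tert-butyldimethylsilyloxy)phenyl]ethan-1-ol F2. F2 is esterified with acid 6 from step 2 (EDC·HCl, DMAP, CHCl3, 40 °C, Steglich-type) to give 11. Step 3 is then not needed.

**Step 2.**
- What may go wrong: incomplete formation and partial precipitation of the C30 Grignard reagent, and its homocoupling and protonation, which leave long-chain hydrocarbons that are hard to separate from the waxy acid.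
- Fallback, from 2 back to 6: acetylide alkylation followed by hydrogenation. Dec-9-ynoic acid is doubly deprotonated with n-BuLi (2 equiv, THF/DMPU, −20 °C) to the dilithium salt of dec-9-ynoic acid F3. F3 is alkylated at the acetylide carbon by 2 (25 → 40 °C) to give tetracont-9-ynoic acid F4 after acidic work-up. Hydrogenation of F4 (H2, Pd/C, THF/EtOAc, 50 °C) gives 6.

**Step 6.**
- What may go wrong: loss of the ester through saponification by adventitious hydroxide in the fluoride reagent, or intermolecular transacylation by the liberated phenoxide. Both become more likely because the wax needs warming.
- Fallback, from 9 back to 12: a phenol protecting group that is removed by acid with loss of gases. Compound 9 is converted with Boc2O and catalytic DMAP (CH2Cl2) into 4-bromophenyl tert-butyl carbonate F5. F5 is coupled with 8 under the conditions of step 5 to give 4-[(tert-butoxycarbonyl)oxy]phenethyl tetracontanoate F6. TFA in CH2Cl2 at 0 °C converts F6 into 12; a primary alkyl ester is stable to these conditions.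

**Step 3.**
- What may go wrong: incomplete conversion in an equilibrium reaction of a poorly soluble acid, and consumption of 2-bromoethanol by acid-catalysed self-etherification at reflux.
- Fallback, from 6 back to 8: the ester is formed at the alkyl C–O bond instead of the acyl C–O bond. Acid 6 is converted with Cs2CO3 in DMF/toluene at 60 °C into caesium tetracontanoate F7. F7 is alkylated with a large excess of 1,2-dibromoethane to give 8; the excess suppresses formation of the ethylene diester.

## Further compounds

F1 | step 5 | [4-(tert-butyldimethylsilyloxy)phenyl]magnesium bromide | CC(C)(C)[Si](C)(C)Oc1ccc([Mg]Br)cc1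
F2 | step 5 | 2-[4-(tert-butyldimethylsilyloxy)phenyl]ethan-1-ol | CC(C)(C)[Si](C)(C)Oc1ccc(CCO)cc1
F3 | step 2 | dilithium salt of dec-9-ynoic acid (lithium 10-lithiodec-9-ynoate) | [Li]C#CCCCCCCCC(=O)O[Li]
F4 | step 2 | tetracont-9-ynoic acid | CCCCCCCCCCCCCCCCCCCCCCCCCCCCCCC#CCCCCCCCC(=O)O
F5 | step 6 | 4-bromophenyl tert-butyl carbonate | CC(C)(C)OC(=O)Oc1ccc(Br)cc1
F6 | step 6 | 4-[(tert-butoxycarbonyl)oxy]phenethyl tetracontanoate | CCCCCCCCCCCCCCCCCCCCCCCCCCCCCCCCCCCCCCCC(=O)OCCc1ccc(OC(=O)OC(C)(C)C)cc1
F7 | step 3 | caesium tetracontanoate | CCCCCCCCCCCCCCCCCCCCCCCCCCCCCCCCCCCCCCCC(=O)[O-].[Cs+]
A1 | alternative 1 | 4-(cyclododec-1-en-1-yl)morpholine | C1(N2CCOCC2)=CCCCCCCCCCC1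
A2 | alternative 1 | octacosanoyl chloride | CCCCCCCCCCCCCCCCCCCCCCCCCCCC(=O)Cl
A3 | alternative 1 | 2-octacosanoylcyclododecan-1-one (racemic) | CCCCCCCCCCCCCCCCCCCCCCCCCCCC(=O)C1CCCCCCCCCCC1=O
A4 | alternative 1 | 13-oxotetracontanoic acid | CCCCCCCCCCCCCCCCCCCCCCCCCCCC(=O)CCCCCCCCCCCC(=O)O
A5 | alternative 1 | tyrosol, 2-(4-hydroxyphenyl)ethan-1-ol | OCCc1ccc(O)cc1
A6 | alternative 2 | 4-hydroxyphenethyl undec-10-enoate | C=CCCCCCCCCC(=O)OCCc1ccc(O)cc1
A7 | alternative 2 | 1-hentriacontene | C=CCCCCCCCCCCCCCCCCCCCCCCCCCCCCC
A8 | alternative 2 | 4-hydroxyphenethyl (E)-tetracont-10-enoate | CCCCCCCCCCCCCCCCCCCCCCCCCCCCC/C=C/CCCCCCCCC(=O)OCCc1ccc(O)cc1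
A9 | alternative 3 | docosanoic acid | CCCCCCCCCCCCCCCCCCCCCC(=O)O
A10 | alternative 3 | 20-[2-(4-acetoxyphenyl)ethoxy]-20-oxoicosanoic acid | OC(=O)CCCCCCCCCCCCCCCCCCC(=O)OCCc1ccc(OC(C)=O)cc1
A11 | alternative 3 | 4-acetoxyphenethyl tetracontanoate | CCCCCCCCCCCCCCCCCCCCCCCCCCCCCCCCCCCCCCCC(=O)OCCc1ccc(OC(C)=O)cc1
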